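**Plan**
- Retrosynthesis: first the ester and silyl masks are removed, then the side chain is cut at its C2'–C3' sp3–sp2 bond (alkylborane plus alkenyl iodide), then the C3=C4 double bond of the pyran ring is opened to an achiral triene. The triene goes back through a trialdehyde and a triol to the O1–C2 ether bond (phenoxide plus bromomethylmalonate).
- Enabling feature: C2 of the pyran ring is fully substituted and carries O1, a methyl group and two carbon arms that each begin with a two-carbon unit (C3=C4 in the ring, C1'–C2' in the chain). Both arms can therefore come from two enantiotopic vinyl groups on one prochiral carbinol carbon.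
- Forward: 2,3-dimethylhydroquinone is monosilylated, formylated, O-alkylated and converted to the triene; ring-closing metathesis from the aryl vinyl group onto one carbinol vinyl group closes the pyran ring. The untouched vinyl group is hydroborated and coupled with the C3'–C12' alkenyl iodide, and a one-pot deprotection ends the route.
- Stereochemistry: (S)-C2 comes from the chiral molybdenum catalyst in the ring closure; the 6E alkene from syn-carboalumination/iodinolysis; the 2E alkene from a stabilised-ylide Wittig reaction.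

Key step: step 7

Assumption: the sense of induction of the chiral molybdenum diolate on this substrate cannot be derived with certainty; the two mirror-image complexes are equally available, and the one that delivers the (S)-chromene is used.

Step 1
Reactants: 1 2,3-dimethylbenzene-1,4-diol (2,3-dimethylhydroquinone)
Product: 2 2,3-dimethyl-4-{[tri(propan-2-yl)silyl]oxy}phenol
Conditions: TIPSCl (1.0 equiv), imidazole, DMF, 0 °C to rt; chromatography, unreacted 1 recycled
Reagents that add atoms: triisopropylsilyl chloride, CC(C)[Si](Cl)(C(C)C)C(C)C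
Why: Statistical monosilylation of one of the two equivalent phenols should give the monosilyl ether, the bulky silyl group slowing the second silylation and later withstanding ylides, hydride and aqueous phosphate.

Step 2
Reactants: 2 2,3-dimethyl-4-{[tri(propan-2-yl)silyl]oxy}phenol
Product: 3 2-hydroxy-3,4-dimethyl-5-{[tri(propan-2-yl)silyl]oxy}benzaldehyde
Conditions: MgCl2, Et3N, (CH2O)n, MeCN, reflux; aq HCl work-up
Reagents that add atoms: paraformaldehyde (formaldehyde), C=O
Why: Magnesium-phenoxide-directed ortho-formylation (Casnati–Skattebøl reaction) can only occur at the single free position ortho to the free hydroxyl group, a second formaldehyde acting as hydride acceptor.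

Step 3
Reactants: 3 2-hydroxy-3,4-dimethyl-5-{[tri(propan-2-yl)silyl]oxy}benzaldehyde; 4 diethyl 2-bromo-2-methylpropanedioate
Product: 5 diethyl 2-(2-formyl-5,6-dimethyl-4-{[tri(propan-2-yl)silyl]oxy}phenoxy)-2-methylpropanedioate
Conditions: K2CO3, DMF, 60 °C
Reagents that add atoms: none
Why: Williamson-type O-alkylation of the phenoxide at the doubly carbonyl-activated tertiary bromide, which has no α-hydrogen and so can neither eliminate nor condense with the aldehyde, installs the oxygen-bearing prochiral quaternary carbon with two identical ester arms.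

Step 4
Reactants: 5 diethyl 2-(2-formyl-5,6-dimethyl-4-{[tri(propan-2-yl)silyl]oxy}phenoxy)-2-methylpropanedioate
Product: 6 2-[2-(hydroxymethyl)-5,6-dimethyl-4-{[tri(propan-2-yl)silyl]oxy}phenoxy]-2-methylpropane-1,3-diol
Conditions: LiBH4, THF, 0 °C to rt; H2O work-up
Reagents that add atoms: none
Why: Borohydride reduction of both esters and the aldehyde to primary alcohols is standard for 2,2-disubstituted malonates and leaves the aryl silyl ether intact.

Step 5
Reactants: 6 2-[2-(hydroxymethyl)-5,6-dimethyl-4-{[tri(propan-2-yl)silyl]oxy}phenoxy]-2-methylpropane-1,3-diol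
Product: 7 2-(2-formyl-5,6-dimethyl-4-{[tri(propan-2-yl)silyl]oxy}phenoxy)-2-methylpropanedial
Conditions: (COCl)2, DMSO, CH2Cl2, −78 °C; Et3N, −78 to 0 °C; non-aqueous filtration, used crude at once
Reagents that add atoms: none
Why: Threefold Swern oxidation under non-aqueous conditions should give the trialdehyde, whose 1,3-dialdehyde part has no α-hydrogen and therefore cannot enolise or epimerise.

Step 6
Reactants: 7 2-(2-formyl-5,6-dimethyl-4-{[tri(propan-2-yl)silyl]oxy}phenoxy)-2-methylpropanedial
Product: 8 {5-ethenyl-2,3-dimethyl-4-[(3-methylpenta-1,4-dien-3-yl)oxy]phenoxy}tri(propan-2-yl)silane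
Conditions: Ph3PCH3Br (4.5 equiv), KHMDS (4.2 equiv), THF, 0 °C; then 7, −78 °C to rt; chromatography on Et3N-deactivated silica
Reagents that add atoms: methyltriphenylphosphonium bromide, C[P+](c1ccccc1)(c1ccccc1)c1ccccc1.[Br-]
Why: Threefold Wittig methylenation with the salt-free unstabilised ylide converts all three aldehydes into vinyl groups and gives the achiral triene in which the two vinyl groups on the carbinol carbon are enantiotopic.

Step 7
Reactants: 8 {5-ethenyl-2,3-dimethyl-4-[(3-methylpenta-1,4-dien-3-yl)oxy]phenoxy}tri(propan-2-yl)silane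
Product: 9 tri(propan-2-yl){[(2S)-2-ethenyl-2,7,8-trimethyl-2H-chromen-6-yl]oxy}silane
Conditions: Mo(N-2,6-iPr2C6H3)(CHCMe2Ph)[3,3'-di-tert-butyl-5,5',6,6'-tetramethylbiphenyl-2,2'-diolate] (5 mol%, one enantiomer, whichever gives 2S), benzene, 22 to 50 °C, N2 stream to remove ethylene, rigorously dry
Reagents that add atoms: none
Why: Proposed new method: the hexavalent molybdenum alkylidene should first exchange at the unhindered aryl vinyl group, and the resulting arylidene should then add in an intramolecular [2+2] fashion to one of the two enantiotopic vinyl groups on the carbinol carbon, cycloreversion of the molybdacyclobutane releasing the chromene and a methylidene that turns over with loss of ethylene. The closest known reaction types are the enantioselective ring-closing metathesis of alkyl divinylcarbinyl ethers to 2-vinyl dihydropyrans with this family of chiral molybdenum diolates and the non-asymmetric ring-closing metathesis of 2-vinylaryl allyl ethers to 2H-chromenes; their union on an aryl divinylcarbinyl ether is the untested part. The pyran ring closes as a six-membered ring by olefin metathesis between the benzylic alkylidene carbon (C4) and the internal carbon of one vinyl group (C3), the only ring size the tether allows. The C2 stereocentre arises by enantiotopic-group selection under control of the chiral biphenolate and the bulky arylimido ligand, which should force the methyl group and the spectator vinyl group into different quadrants of the two diastereomeric metallacyclobutane transition states. The step needs site-selective initiation and kinetic control: both carbinol vinyl groups sit on a fully substituted carbon and load slowly, so the catalyst should enter at the styrene, and the vinyl group left in the product is too hindered to re-enter metathesis once ethylene is swept out, so the selectivity should not erode.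

Step 8
Reactants: 10 pent-4-yn-1-ol
Product: 12 (E)-5-iodo-4-methylpent-4-en-1-ol, via alkenylalane 11 (not isolated)
Conditions: AlMe3 (3 equiv), Cp2ZrCl2 (0.25 equiv), CH2Cl2, 0 °C to rt; then I2, THF, −30 to 0 °C; aq K2CO3
Reagents that add atoms: trimethylaluminium, C[Al](C)C; iodine, [I][I]
Why: Zirconium-catalysed syn-carboalumination of the terminal alkyne (Negishi carboalumination) places methyl and aluminium cis on the new double bond, and iodinolysis of the alkenyl–aluminium bond with retention fixes the (E)-geometry.

Step 9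
Reactants: 12 (E)-5-iodo-4-methylpent-4-en-1-ol
Product: 13 (E)-5-iodo-4-methylpent-4-enal
Conditions: Dess–Martin periodinane, CH2Cl2, 0 °C to rt
Reagents that add atoms: none
Why: Dess–Martin oxidation of the primary alcohol stops at the aldehyde and leaves the alkenyl iodide and its geometry untouched.

Step 10
Reactants: 14 methyl (triphenylphosphoranylidene)acetate; 15 5-bromo-2-methylpent-2-ene
Product: 17 methyl 6-methyl-2-(triphenylphosphoranylidene)hept-5-enoate, via phosphonium bromide 16 (not isolated)
Conditions: 15 (1.5 equiv), K2CO3, NaI (10 mol%), MeCN, 80 °C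
Reagents that add atoms: none
Why: Iodide-catalysed SN2 C-alkylation of the ester-stabilised ylide by the primary bromide gives the α-substituted phosphonium salt, which carbonate deprotonates in the flask to the α-alkylated stabilised ylide, so that no ylide is lost to transylidation.

Step 11
Reactants: 13 (E)-5-iodo-4-methylpent-4-enal; 17 methyl 6-methyl-2-(triphenylphosphoranylidene)hept-5-enoate
Product: 18 methyl (2E,6E)-7-iodo-6-methyl-2-(4-methylpent-3-en-1-yl)hepta-2,6-dienoate
Conditions: toluene, 90 °C
Reagents that add atoms: none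
Why: Wittig olefination with an α-branched ester-stabilised ylide is governed by the more stable oxaphosphetane and should place the ester trans to the new alkyl chain, which is the (2E) geometry of the target.

Step 12
Reactants: 9 tri(propan-2-yl){[(2S)-2-ethenyl-2,7,8-trimethyl-2H-chromen-6-yl]oxy}silane; 18 methyl (2E,6E)-7-iodo-6-methyl-2-(4-methylpent-3-en-1-yl)hepta-2,6-dienoate
Product: 20 methyl (2E,6E)-6-methyl-2-(4-methylpent-3-en-1-yl)-9-[(2S)-2,7,8-trimethyl-6-{[tri(propan-2-yl)silyl]oxy}-2H-chromen-2-yl]nona-2,6-dienoate, via B-alkyl-9-BBN adduct 19 (not isolated)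
Conditions: 9-BBN dimer (0.55 equiv), THF, 0 °C to rt; then 18, PdCl2(dppf) (5 mol%), AsPh3, aq K3PO4, DMF, rt, degassed, dark
Reagents that add atoms: none
Why: 9-BBN adds anti-Markovnikov to the monosubstituted vinyl group far faster than to the cis-disubstituted, aryl-conjugated ring alkene, and the primary alkylborane then couples with the alkenyl iodide with retention of its (E)-geometry (B-alkyl Suzuki–Miyaura coupling) without touching the quaternary stereocentre.

Step 13
Reactants: 20 methyl (2E,6E)-6-methyl-2-(4-methylpent-3-en-1-yl)-9-[(2S)-2,7,8-trimethyl-6-{[tri(propan-2-yl)silyl]oxy}-2H-chromen-2-yl]nona-2,6-dienoate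
Product: 22 (2E,6E)-9-[(2S)-6-hydroxy-2,7,8-trimethyl-2H-chromen-2-yl]-6-methyl-2-(4-methylpent-3-en-1-yl)nona-2,6-dienoic acid, via phenol methyl ester 21 (not isolated)
Conditions: TBAF, THF, 0 °C; then LiOH, MeOH/H2O, 45 °C, argon, dark; aq HCl to pH 3
Reagents that add atoms: lithium hydroxide, [Li+].[OH-]
Why: Fluoride cleaves the aryl silyl ether and hydroxide then saponifies the hindered conjugated methyl ester by acyl–oxygen cleavage, oxygen and light being excluded because the electron-rich chromenol oxidises in base and 2H-chromenes can ring-open photochemically, and neither operation touches the stereocentre or the alkene geometries.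

**Compound list**
1 | 2,3-dimethylbenzene-1,4-diol | Cc1c(C)c(O)ccc1O | starting material
2 | 2,3-dimethyl-4-{[tri(propan-2-yl)silyl]oxy}phenol | Cc1c(C)c(O[Si](C(C)C)(C(C)C)C(C)C)ccc1O | intermediate
3 | 2-hydroxy-3,4-dimethyl-5-{[tri(propan-2-yl)silyl]oxy}benzaldehyde | O=Cc1cc(O[Si](C(C)C)(C(C)C)C(C)C)c(C)c(C)c1O | intermediate
4 | diethyl 2-bromo-2-methylpropanedioate | CCOC(=O)C(C)(Br)C(=O)OCC | starting material
5 | diethyl 2-(2-formyl-5,6-dimethyl-4-{[tri(propan-2-yl)silyl]oxy}phenoxy)-2-methylpropanedioate | CCOC(=O)C(C)(Oc1c(C=O)cc(O[Si](C(C)C)(C(C)C)C(C)C)c(C)c1C)C(=O)OCC | intermediate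
6 | 2-[2-(hydroxymethyl)-5,6-dimethyl-4-{[tri(propan-2-yl)silyl]oxy}phenoxy]-2-methylpropane-1,3-diol | OCC(C)(CO)Oc1c(CO)cc(O[Si](C(C)C)(C(C)C)C(C)C)c(C)c1C | intermediate
7 | 2-(2-formyl-5,6-dimethyl-4-{[tri(propan-2-yl)silyl]oxy}phenoxy)-2-methylpropanedial | O=CC(C)(C=O)Oc1c(C=O)cc(O[Si](C(C)C)(C(C)C)C(C)C)c(C)c1C | intermediate
8 | {5-ethenyl-2,3-dimethyl-4-[(3-methylpenta-1,4-dien-3-yl)oxy]phenoxy}tri(propan-2-yl)silane | C=CC(C)(C=C)Oc1c(C=C)cc(O[Si](C(C)C)(C(C)C)C(C)C)c(C)c1C | intermediate
9 | tri(propan-2-yl){[(2S)-2-ethenyl-2,7,8-trimethyl-2H-chromen-6-yl]oxy}silane | C=C[C@@]1(C)C=Cc2cc(O[Si](C(C)C)(C(C)C)C(C)C)c(C)c(C)c2O1 | intermediate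
10 | pent-4-yn-1-ol | C#CCCCO | starting material
11 | dimethylaluminium (E)-5-(dimethylalumanyl)-4-methylpent-4-en-1-olate (alkenylalane, not isolated) | C[Al](C)OCCC/C(C)=C/[Al](C)C | intermediate
12 | (E)-5-iodo-4-methylpent-4-en-1-ol | OCCC/C(C)=C/I | intermediate
13 | (E)-5-iodo-4-methylpent-4-enal | O=CCC/C(C)=C/I | intermediate
14 | methyl (triphenylphosphoranylidene)acetate | COC(=O)C=P(c1ccccc1)(c1ccccc1)c1ccccc1 | starting material
15 | 5-bromo-2-methylpent-2-ene | CC(C)=CCCBr | starting material
16 | (1-methoxy-6-methyl-1-oxohept-5-en-2-yl)triphenylphosphonium bromide (not isolated) | COC(=O)C(CCC=C(C)C)[P+](c1ccccc1)(c1ccccc1)c1ccccc1.[Br-] | intermediate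
17 | methyl 6-methyl-2-(triphenylphosphoranylidene)hept-5-enoate | COC(=O)C(CCC=C(C)C)=P(c1ccccc1)(c1ccccc1)c1ccccc1 | intermediate
18 | methyl (2E,6E)-7-iodo-6-methyl-2-(4-methylpent-3-en-1-yl)hepta-2,6-dienoate | CC(C)=CCC/C(=C\CC/C(C)=C/I)C(=O)OC | intermediate
19 | 9-{2-[(2S)-2,7,8-trimethyl-6-{[tri(propan-2-yl)silyl]oxy}-2H-chromen-2-yl]ethyl}-9-borabicyclo[3.3.1]nonane (not isolated) | C1CCC2CCCC1B2CC[C@@]3(C)C=Cc4cc(O[Si](C(C)C)(C(C)C)C(C)C)c(C)c(C)c4O3 | intermediate
20 | methyl (2E,6E)-6-methyl-2-(4-methylpent-3-en-1-yl)-9-[(2S)-2,7,8-trimethyl-6-{[tri(propan-2-yl)silyl]oxy}-2H-chromen-2-yl]nona-2,6-dienoate | CC(C)=CCC/C(=C\CC/C(C)=C/CC[C@@]1(C)C=Cc2cc(O[Si](C(C)C)(C(C)C)C(C)C)c(C)c(C)c2O1)C(=O)OC | intermediate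
21 | methyl (2E,6E)-9-[(2S)-6-hydroxy-2,7,8-trimethyl-2H-chromen-2-yl]-6-methyl-2-(4-methylpent-3-en-1-yl)nona-2,6-dienoate (not isolated) | CC(C)=CCC/C(=C\CC/C(C)=C/CC[C@@]1(C)C=Cc2cc(O)c(C)c(C)c2O1)C(=O)OC | intermediate
22 | (2E,6E)-9-[(2S)-6-hydroxy-2,7,8-trimethyl-2H-chromen-2-yl]-6-methyl-2-(4-methylpent-3-en-1-yl)nona-2,6-dienoic acid | CC(C)=CCC/C(=C\CC/C(C)=C/CC[C@@]1(C)C=Cc2cc(O)c(C)c(C)c2O1)C(=O)O | target

Total steps: 13. Longest linear sequence: 9 steps (steps 1 to 7, then 12 and 13).

**Steps most likely to fail**

Step 7 (proposed new method). The chiral diolate may discriminate poorly between the two enantiotopic vinyl groups, the hindered ortho-alkoxystyrene may load slowly onto molybdenum, or the catalyst may be killed by traces of aldehyde or phosphine oxide carried over from step 6. The fallback uses known chemistry and replaces catalyst control by resolution. It sets out from 8: ring-closing metathesis with the second-generation Grubbs catalyst RuCl2(PCy3)(H2IMes)(=CHPh) in CH2Cl2 at 40 °C, a standard closure of 2-vinylaryl allyl ethers, should give racemic tri(propan-2-yl){[2-ethenyl-2,7,8-trimethyl-2H-chromen-6-yl]oxy}silane F1. Preparative chromatography on a cellulose tris(3,5-dimethylphenylcarbamate) stationary phase would separate it into 9 and the (R)-enantiomer F2. The route is rejoined at 9.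

Step 3. Substitution at the tertiary carbon may be slow because the phenoxide is flanked on both sides and is weakened by conjugation and chelation with the ortho-formyl group. Bromine transfer from 4 to the phenoxide may compete, and the silyl ether may be lost on long heating with carbonate. The fallback removes the formyl group before the ether is made and sets out from 3. Wittig methylenation (Ph3PCH3Br, KHMDS, 2.2 equiv) should give 6-ethenyl-2,3-dimethyl-4-{[tri(propan-2-yl)silyl]oxy}phenol F3, whose phenoxide is neither chelated nor deactivated. Alkylation with 4 (K2CO3, DMF) would give diethyl 2-(2-ethenyl-5,6-dimethyl-4-{[tri(propan-2-yl)silyl]oxy}phenoxy)-2-methylpropanedioate F4. LiBH4 reduction would give 2-(2-ethenyl-5,6-dimethyl-4-{[tri(propan-2-yl)silyl]oxy}phenoxy)-2-methylpropane-1,3-diol F5, and Swern oxidation would give 2-(2-ethenyl-5,6-dimethyl-4-{[tri(propan-2-yl)silyl]oxy}phenoxy)-2-methylpropanedial F6. Twofold Wittig methylenation rejoins the route at 8.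

Step 6. The non-enolisable 1,3-dialdehyde may be deformylated by base or ylide (retro-Claisen-type C–C cleavage), may hydrate or oligomerise, or the threefold olefination may stop short. The fallback never places two aldehydes on the quaternary carbon and sets out from 3. Opening of 2-methyl-2-vinyloxirane by the phenol through a zerovalent palladium π-allyl intermediate (Pd2(dba)3, racemic trans-N,N'-(cyclohexane-1,2-diyl)bis[2-(diphenylphosphanyl)benzamide], CH2Cl2, rt) attacks the tertiary allyl terminus next to the alkoxide. It should give racemic 2-[(1-hydroxy-2-methylbut-3-en-2-yl)oxy]-3,4-dimethyl-5-{[tri(propan-2-yl)silyl]oxy}benzaldehyde F7, whose chirality is erased later. Dess–Martin oxidation would give 3,4-dimethyl-2-[(2-methyl-1-oxobut-3-en-2-yl)oxy]-5-{[tri(propan-2-yl)silyl]oxy}benzaldehyde F8, and twofold Wittig methylenation rejoins the route at 8.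

**Further compounds**
F1 | step 7 | racemic tri(propan-2-yl){[2-ethenyl-2,7,8-trimethyl-2H-chromen-6-yl]oxy}silane | C=CC1(C)C=Cc2cc(O[Si](C(C)C)(C(C)C)C(C)C)c(C)c(C)c2O1
F2 | step 7 | tri(propan-2-yl){[(2R)-2-ethenyl-2,7,8-trimethyl-2H-chromen-6-yl]oxy}silane | C=C[C@]1(C)C=Cc2cc(O[Si](C(C)C)(C(C)C)C(C)C)c(C)c(C)c2O1
F3 | step 3 | 6-ethenyl-2,3-dimethyl-4-{[tri(propan-2-yl)silyl]oxy}phenol | C=Cc1cc(O[Si](C(C)C)(C(C)C)C(C)C)c(C)c(C)c1O
F4 | step 3 | diethyl 2-(2-ethenyl-5,6-dimethyl-4-{[tri(propan-2-yl)silyl]oxy}phenoxy)-2-methylpropanedioate | CCOC(=O)C(C)(Oc1c(C=C)cc(O[Si](C(C)C)(C(C)C)C(C)C)c(C)c1C)C(=O)OCC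
F5 | step 3 | 2-(2-ethenyl-5,6-dimethyl-4-{[tri(propan-2-yl)silyl]oxy}phenoxy)-2-methylpropane-1,3-diol | OCC(C)(CO)Oc1c(C=C)cc(O[Si](C(C)C)(C(C)C)C(C)C)c(C)c1C
F6 | step 3 | 2-(2-ethenyl-5,6-dimethyl-4-{[tri(propan-2-yl)silyl]oxy}phenoxy)-2-methylpropanedial | O=CC(C)(C=O)Oc1c(C=C)cc(O[Si](C(C)C)(C(C)C)C(C)C)c(C)c1C
F7 | step 6 | 2-[(1-hydroxy-2-methylbut-3-en-2-yl)oxy]-3,4-dimethyl-5-{[tri(propan-2-yl)silyl]oxy}benzaldehyde (racemic) | C=CC(C)(CO)Oc1c(C=O)cc(O[Si](C(C)C)(C(C)C)C(C)C)c(C)c1C
F8 | step 6 | 3,4-dimethyl-2-[(2-methyl-1-oxobut-3-en-2-yl)oxy]-5-{[tri(propan-2-yl)silyl]oxy}benzaldehyde (racemic) | C=CC(C)(C=O)Oc1c(C=O)cc(O[Si](C(C)C)(C(C)C)C(C)C)c(C)c1C
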